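**Retrosynthetic overview**

- Feature: in ring A the chain C19–C4–C3–C2–C1 (carboxyl carbon, deoxy carbon, two cis oxygens, CH2) is a 2-deoxy-L-erythro-pentose; it is tied to ring B by C4–C5 and C1–C10, and C19 bridges to C10 through the lactone oxygen.
- Disconnections: 19,10-lactone by iodolactonisation of the 1(10)-ene 19-acid; C4–C5 and ring A by Ireland–Claisen ring contraction of the sugar δ-lactone across C10=C5 of ring B; C1–C10 by CrCl2/NiCl2 coupling of the ring B enol triflate with the sugar aldehyde.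
- The lactone must carry C10 cis to the acetonide (C1–O threo to C2–O), so C1 is set by oxidation and Felkin-type reduction after the coupling, not by the coupling itself.
- B/C/D ketone: ring B from (S)-4-silyloxycyclopentenone (C7 by photochemical hydroxymethylation, C15–C17 by propargyl addition), ring C by Diels–Alder reaction with a 2-silyloxybutadiene, ring D by SmI2 ketyl–alkyne closure.
- Ring order: B, C, D, the δ-lactone, ring A, the γ-lactone.

Key step: step 21

Assumption: 2-deoxy-L-ribose (the 2-deoxypentose of the L-arabinose series) and (S)-4-(tert-butyldimethylsilyloxy)cyclopent-2-enone are bought as single enantiomers; gibberellane numbering (C1 to C19, C7 being the carboxyl carbon on C6) is used for all intermediates.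

**Route**

Step 1
Reactants: 1 (S)-4-(tert-butyldimethylsilyloxy)cyclopent-2-en-1-one; 2 methanol
Product: 3 (3R,4S)-4-(tert-butyldimethylsilyloxy)-3-(hydroxymethyl)cyclopentan-1-one
Conditions: hν (350 nm), Ph2CO (0.2 equiv), MeOH (degassed), rt
Reagents that add atoms: methanol (compound 2), CO
Why: Benzophenone-sensitised radical conjugate addition of the hydroxymethyl radical to the enone should place C7 on C6 trans to the silyloxy group, which sets the C6 stereocentre.

Step 2
Reactants: 3
Product: 4 (3R,4S)-4-(tert-butyldimethylsilyloxy)-3-[(tert-butyldiphenylsilyloxy)methyl]cyclopentan-1-one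
Conditions: TBDPSCl, imidazole, CH2Cl2, 0 °C
Reagents that add atoms: tert-butyl(chloro)diphenylsilane, CC(C)(C)[Si](Cl)(c1ccccc1)c1ccccc1
Why: Silylation of the primary alcohol with an acid- and Lewis-acid-robust group; mild base at 0 °C should avoid β-elimination of the silyloxy ketone.

Step 3
Reactants: 4; 2 methanol
Product: 6 (1S,2R)-2-[(tert-butyldiphenylsilyloxy)methyl]-4,4-dimethoxycyclopentan-1-ol, via silyloxy dimethyl ketal 5 (not isolated)
Conditions: HC(OMe)3, CSA (0.2 equiv), MeOH, rt to 40 °C
Reagents that add atoms: trimethyl orthoformate, COC(OC)OC; methanol (compound 2), CO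
Why: Acid-catalysed ketalisation masks C10, and the same acid in methanol then cleaves the secondary tert-butyldimethylsilyl ether while the tert-butyldiphenylsilyl ether survives, freeing the C8 hydroxyl.

Step 4
Reactants: 6
Product: 8 (R)-5-[(tert-butyldiphenylsilyloxy)methyl]-3-methoxycyclopent-2-en-1-one, via β-keto ketal 7 (not isolated)
Conditions: DMP, NaHCO3, CH2Cl2, 0 °C to rt; then TsOH·H2O (cat.), CH2Cl2, rt
Reagents that add atoms: none
Why: Dess–Martin oxidation gives the β-keto ketal, which loses methanol under acid to the vinylogous ester with the carbonyl at C8 and the enol ether at C10; the ketal position fixes this regiochemistry, and ionisation of the ketal should be much faster than acid-catalysed enolisation towards C6.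

Step 5
Reactants: 8; 9 propargyl bromide
Product: 11 (S)-4-[(tert-butyldiphenylsilyloxy)methyl]-3-(prop-2-yn-1-yl)cyclopent-2-en-1-one, via tertiary carbinol 10 (not isolated)
Conditions: 9, Mg, HgCl2 (cat.), Et2O, 0 °C; add 8, −78 to 0 °C; then 1 M HCl, THF, 0 °C
Reagents that add atoms: propargyl bromide (compound 9, used as propargylmagnesium bromide), C#CCBr
Why: Stork–Danheiser sequence: 1,2-addition of the propargyl Grignard reagent to the vinylogous ester and acid hydrolysis transpose the enone, so C8 carries C15–C17 and C10 becomes the carbonyl.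

Step 6
Reactants: 12 methyl vinyl ketone
Product: 13 2-(tert-butyldimethylsilyloxy)buta-1,3-diene
Conditions: TBSOTf, Et3N, Et2O, 0 °C
Reagents that add atoms: tert-butyldimethylsilyl trifluoromethanesulfonate, CC(C)(C)[Si](C)(C)OS(=O)(=O)C(F)(F)F
Why: Soft enolisation and O-silylation of the methyl ketone gives the 2-silyloxydiene.

Step 7
Reactants: 11; 13
Product: 14 all-cis 5-(tert-butyldimethylsilyloxy)-3-[(tert-butyldiphenylsilyloxy)methyl]-3a-(prop-2-yn-1-yl)-2,3,3a,4,7,7a-hexahydro-1H-inden-1-one
Conditions: AlBr3/AlMe3 (10:1, 0.3 equiv), toluene/CH2Cl2, −10 °C to rt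
Reagents that add atoms: none
Why: Lewis-acid-promoted Diels–Alder reaction of a hindered β,β-disubstituted cyclopentenone with a 2-silyloxydiene (mixed AlBr3/AlMe3 activation is the known remedy for such dienophiles): the nucleophilic diene terminus C14 bonds to C8, the diene adds opposite the C6 substituent and suprafacial addition gives the cis ring fusion, which sets C8 and C9.

Step 8
Reactants: 14
Product: 16 hydroxy ketone with the C10 alcohol and the C13 ketone, via hydroxy silyl enol ether 15 (not isolated)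
Conditions: NaBH4, MeOH/THF, −40 to 0 °C; then 1 M HCl, THF, rt
Reagents that add atoms: none
Why: Hydride reduction masks the C10 ketone (its configuration is a placeholder, drawn for attack from the convex face) and acid hydrolysis of the silyl enol ether frees the C13 ketone, so only C13 can form a ketyl in step 9.

Step 9
Reactants: 16
Product: 17 B/C/D diol with the C10 secondary alcohol, the C13 tertiary alcohol and the C16 methylene group
Conditions: SmI2 (2.5 equiv), HMPA, t-BuOH, THF, 0 °C to rt
Reagents that add atoms: none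
Why: Ketyl–alkyne reductive cyclisation (5-exo-dig attack of the C13 ketyl on C16) closes ring D as the bicyclo[3.2.1]octane; the C13 configuration is dictated by the bridge from C8.

Step 10
Reactants: 17
Product: 18 B/C/D hydroxy ketone with the C10 ketone and the free C13 alcohol
Conditions: DMP, NaHCO3, CH2Cl2, 0 °C to rt
Reagents that add atoms: none
Why: Dess–Martin oxidation of the secondary alcohol; the tertiary allylic alcohol cannot be oxidised.

Step 11
Reactants: 18
Product: 19 B/C/D ketone with the C13 tert-butyldimethylsilyl ether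
Conditions: TBSOTf, 2,6-lutidine, CH2Cl2, −78 to 0 °C
Reagents that add atoms: tert-butyldimethylsilyl trifluoromethanesulfonate, CC(C)(C)[Si](C)(C)OS(=O)(=O)C(F)(F)F
Why: Silyl triflate silylation of the hindered tertiary alcohol; the weak base should not convert the ketone into a silyl enol ether at low temperature.

Step 12
Reactants: 19
Product: 20 ring B enol triflate (C10–OTf, C10=C5)
Conditions: KN(SiMe3)2, THF, −78 °C; then PhNTf2, −78 to 0 °C
Reagents that add atoms: N-phenylbis(trifluoromethanesulfonimide), O=S(=O)(N(c1ccccc1)S(=O)(=O)C(F)(F)F)C(F)(F)F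
Why: Kinetic deprotonation at the C5 methylene (C9 is a ring-fusion methine next to the quaternary C8) and O-triflation of the enolate.

Step 13
Reactants: 21 2-deoxy-L-ribose
Product: 22 2-deoxy-3,4-O-isopropylidene-L-erythro-pentopyranose (anomeric mixture)
Conditions: 2-methoxypropene, PPTS (cat.), EtOAc, 0 °C
Reagents that add atoms: 2-methoxypropene, C=C(C)OC
Why: Kinetic acetonation of the cis-3,4-diol of the pyranose form leaves the anomeric hydroxyl free.

Step 14
Reactants: 22
Product: 23 2-deoxy-3,4-O-isopropylidene-L-erythro-pentono-1,5-lactone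
Conditions: TEMPO (0.1 equiv), PhI(OAc)2, CH2Cl2, rt
Reagents that add atoms: none
Why: Oxoammonium oxidation of the lactol to the δ-lactone under conditions that spare the acetonide.

Step 15
Reactants: 23; 2 methanol
Product: 24 methyl 2-[(4R,5S)-5-(hydroxymethyl)-2,2-dimethyl-1,3-dioxolan-4-yl]acetate
Conditions: Et3N (0.2 equiv), MeOH, rt; evaporate below 25 °C and use at once
Reagents that add atoms: methanol (compound 2), CO
Why: Base-catalysed methanolysis in methanol as solvent shifts the lactone–hydroxy ester equilibrium to the open ester and frees the primary C1 hydroxyl; the mild base should not cause β-elimination.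

Step 16
Reactants: 24
Product: 25 methyl 2-[(4R,5R)-5-formyl-2,2-dimethyl-1,3-dioxolan-4-yl]acetate
Conditions: DMP, NaHCO3, CH2Cl2, 0 °C; used at once
Reagents that add atoms: none
Why: Buffered Dess–Martin oxidation gives the aldehyde without epimerising the cis-dioxolane.

Step 17
Reactants: 20; 25
Product: 26 coupled allylic alcohol (C1 epimers; C1 bonded to C10; C19 methyl ester)
Conditions: CrCl2 (4 equiv), NiCl2 (0.05 equiv), DMF, rt
Reagents that add atoms: none
Why: Nozaki–Hiyama–Kishi coupling: the alkenyl–chromium reagent generated from the enol triflate by CrCl2 with catalytic NiCl2 adds chemoselectively to the aldehyde in the presence of the methyl ester and forms C1–C10; the epimers are not separated because C1 is reset in steps 18 and 19.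

Step 18
Reactants: 26
Product: 27 enone (C1 ketone conjugated with C10=C5)
Conditions: DMP, NaHCO3, CH2Cl2, 0 °C to rt
Reagents that add atoms: none
Why: Dess–Martin oxidation of the allylic alcohols converges both C1 epimers to one ketone.

Step 19
Reactants: 27
Product: 29 all-cis δ-lactone without the C4 methyl group, via threo hydroxy ester 28 (not isolated)
Conditions: LiBH(s-Bu)3, THF, −78 °C; warm to rt; aq. NH4Cl; then PPTS (cat.), toluene, 50 °C to complete ring closure
Reagents that add atoms: none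
Why: Felkin–Anh 1,2-reduction by the bulky, non-chelating hydride (attack anti to the C2–O bond) should give the C1 alkoxide threo to the C2 oxygen, which closes onto the methyl ester by intramolecular transesterification; this places C10 cis to the acetonide on the lactone.

Step 20
Reactants: 29; 30 iodomethane
Product: 31 4-methyl δ-lactone (Ireland–Claisen precursor; methyl trans to the acetonide)
Conditions: LiN(iPr)2, THF, −78 °C; then MeI, DMPU, −78 to −40 °C
Reagents that add atoms: iodomethane (compound 30), CI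
Why: Lactone enolate alkylation from the face opposite the acetonide and the C1 substituent; at −78 °C the enolate should alkylate before it expels the C3 oxygen, and the C4 configuration is of no consequence because C4 becomes trigonal in step 21.

Step 21
Reactants: 31
Product: 34 ring A 1(10)-ene 19-acid, via silyl ketene acetal 32 (not isolated), via trimethylsilyl ester 33 (not isolated)
Conditions: Me3SiCl/Et3N, THF, −78 °C; add LiN(iPr)2; warm to rt; toluene, 80 °C; then aq. citric acid
Reagents that add atoms: none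
Why: LiN(iPr)2 in the presence of Me3SiCl converts the lactone into the cyclic silyl ketene acetal C4=C19, whose [3,3] sigmatropic shift (Ireland–Claisen rearrangement of a lactone enolate, the known ring-contracting variant used for alkenyl lactones and dioxanones) forms C4–C5 while C1–O breaks and the alkene moves to C1=C10; aqueous work-up cleaves the silyl ester. Ring A closes as a six-membered carbocycle through a boat-like bicyclo[2.2.2]-type array in which C2–C3, O–C19 and C10=C5 bridge C1 and C4, so the closure is a sigmatropic ring contraction of the δ-lactone and not a polar cyclisation. C4 is set by the lactone face that carries the C10 substituent (cis to the acetonide, so C19 ends trans to the C3 oxygen and C18 cis to it). C5 is set by suprafacial transfer from C1 across the ring B alkene to the face opposite the C7 side chain, which places C6 and C19 cis. The step needs silylation to outrun β-elimination of the C3 oxygen: in the ground-state half-chair the C4–H bond is axial while the C3–O bond lies near the enolate plane, the base is added to the lactone/Me3SiCl mixture, and C4 is the only acidic position.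

Step 22
Reactants: 34
Product: 35 1β-iodo 19,10-lactone
Conditions: iodine, NaHCO3, THF/H2O, 0 °C, dark
Reagents that add atoms: iodine, II
Why: Iodolactonisation: the C19 carboxylate on the α face opens the iodonium ion of C1=C10 at the tertiary C10 (γ-lactone, anti addition), which sets C10; the silylated exocyclic alkene has no internal nucleophile and should stay intact.

Step 23
Reactants: 35
Product: 36 19,10-lactone with C1 as CH2
Conditions: Bu3SnH, AIBN (cat.), toluene, 80 °C
Reagents that add atoms: none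
Why: Radical chain deiodination; hydrogen transfer to the C1 radical is faster than any fragmentation of the neighbouring C–O bonds.

Step 24
Reactants: 36
Product: 37 diol with the free C7 and C13 hydroxyls (acetonide kept)
Conditions: Bu4NF, THF, 50 °C
Reagents that add atoms: none
Why: Fluoride cleaves both silyl ethers; the C3 oxygen stays in the acetonide, so no retro-aldol epimerisation at C3 can occur under the basic conditions.

Step 25
Reactants: 37
Product: 39 2,3-acetonide of the target gibberellin (C7 acid), via aldehyde 38 (not isolated)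
Conditions: TEMPO (0.2 equiv), PhI(OAc)2 (2.5 equiv), MeCN/pH 7 buffer, rt
Reagents that add atoms: water, O
Why: Oxoammonium oxidation of the primary alcohol through the aldehyde hydrate to the acid; the tertiary C13 alcohol cannot be oxidised and the near-neutral medium should not epimerise C6.

Step 26
Reactants: 39
Product: 40 target gibberellin (2β,3β,13-trihydroxy 19,10-lactone 7-acid)
Conditions: AcOH/H2O (4:1), 40 °C
Reagents that add atoms: none
Why: Mild acid hydrolysis of the cis-fused acetonide; these conditions should not rearrange the 13-hydroxy-16-ene unit.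

**Compound list**

1 | (S)-4-(tert-butyldimethylsilyloxy)cyclopent-2-en-1-one | O=C1C=C[C@@H](O[Si](C)(C)C(C)(C)C)C1 | starting material
2 | methanol | CO | starting material
3 | (3R,4S)-4-(tert-butyldimethylsilyloxy)-3-(hydroxymethyl)cyclopentan-1-one | O=C1C[C@H](CO)[C@@H](O[Si](C)(C)C(C)(C)C)C1 | intermediate
4 | (3R,4S)-4-(tert-butyldimethylsilyloxy)-3-[(tert-butyldiphenylsilyloxy)methyl]cyclopentan-1-one | O=C1C[C@H](CO[Si](c2ccccc2)(c2ccccc2)C(C)(C)C)[C@@H](O[Si](C)(C)C(C)(C)C)C1 | intermediate
5 | dimethyl ketal of 4 (not isolated) | COC1(OC)C[C@H](CO[Si](c2ccccc2)(c2ccccc2)C(C)(C)C)[C@@H](O[Si](C)(C)C(C)(C)C)C1 | intermediate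
6 | (1S,2R)-2-[(tert-butyldiphenylsilyloxy)methyl]-4,4-dimethoxycyclopentan-1-ol | COC1(OC)C[C@H](CO[Si](c2ccccc2)(c2ccccc2)C(C)(C)C)[C@@H](O)C1 | intermediate
7 | (R)-2-[(tert-butyldiphenylsilyloxy)methyl]-4,4-dimethoxycyclopentan-1-one (not isolated) | COC1(OC)C[C@H](CO[Si](c2ccccc2)(c2ccccc2)C(C)(C)C)C(=O)C1 | intermediate
8 | (R)-5-[(tert-butyldiphenylsilyloxy)methyl]-3-methoxycyclopent-2-en-1-one | COC1=CC(=O)[C@@H](CO[Si](c2ccccc2)(c2ccccc2)C(C)(C)C)C1 | intermediate
9 | propargyl bromide (3-bromoprop-1-yne) | C#CCBr | starting material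
10 | 1,2-adduct: 5-[(tert-butyldiphenylsilyloxy)methyl]-3-methoxy-1-(prop-2-yn-1-yl)cyclopent-2-en-1-ol, carbinol epimers (not isolated) | COC1=CC(O)(CC#C)[C@@H](CO[Si](c2ccccc2)(c2ccccc2)C(C)(C)C)C1 | intermediate
11 | (S)-4-[(tert-butyldiphenylsilyloxy)methyl]-3-(prop-2-yn-1-yl)cyclopent-2-en-1-one | O=C1C=C(CC#C)[C@@H](CO[Si](c2ccccc2)(c2ccccc2)C(C)(C)C)C1 | intermediate
12 | methyl vinyl ketone | C=CC(C)=O | starting material
13 | 2-(tert-butyldimethylsilyloxy)buta-1,3-diene | C=CC(=C)O[Si](C)(C)C(C)(C)C | intermediate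
14 | cis-fused hydrindenone: 5-(tert-butyldimethylsilyloxy)-3-[(tert-butyldiphenylsilyloxy)methyl]-3a-(prop-2-yn-1-yl)-2,3,3a,4,7,7a-hexahydro-1H-inden-1-one; silyloxymethyl, propargyl and the ring-fusion hydrogen on one face | C#CC[C@]12CC(O[Si](C)(C)C(C)(C)C)=CC[C@H]1C(=O)C[C@@H]2CO[Si](c3ccccc3)(c3ccccc3)C(C)(C)C | intermediate
15 | C10 alcohol of 14 with the C13 silyl enol ether (not isolated) | C#CC[C@]12CC(O[Si](C)(C)C(C)(C)C)=CC[C@H]1[C@@H](O)C[C@@H]2CO[Si](c3ccccc3)(c3ccccc3)C(C)(C)C | intermediate
16 | cis-fused 3-[(tert-butyldiphenylsilyloxy)methyl]-1-hydroxy-3a-(prop-2-yn-1-yl)octahydro-5H-inden-5-one (C10 alcohol, C13 ketone) | C#CC[C@]12CC(=O)CC[C@H]1[C@@H](O)C[C@@H]2CO[Si](c3ccccc3)(c3ccccc3)C(C)(C)C | intermediate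
17 | B/C/D diol: C10 secondary alcohol, C13 bridgehead alcohol, C16 exocyclic methylene, C7 silyl ether | C=C1C[C@]23C[C@@]1(O)CC[C@H]2[C@@H](O)C[C@@H]3CO[Si](c4ccccc4)(c4ccccc4)C(C)(C)C | intermediate
18 | B/C/D hydroxy ketone: C10 ketone, free C13 alcohol | C=C1C[C@]23C[C@@]1(O)CC[C@H]2C(=O)C[C@@H]3CO[Si](c4ccccc4)(c4ccccc4)C(C)(C)C | intermediate
19 | B/C/D ketone: C10 ketone, C13 tert-butyldimethylsilyl ether, C7 tert-butyldiphenylsilyl ether | C=C1C[C@]23C[C@@]1(O[Si](C)(C)C(C)(C)C)CC[C@H]2C(=O)C[C@@H]3CO[Si](c4ccccc4)(c4ccccc4)C(C)(C)C | intermediate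
20 | ring B enol triflate of 19 (C10–OTf, C10=C5) | C=C1C[C@]23C[C@@]1(O[Si](C)(C)C(C)(C)C)CC[C@H]2C(OS(=O)(=O)C(F)(F)F)=C[C@@H]3CO[Si](c4ccccc4)(c4ccccc4)C(C)(C)C | intermediate
21 | 2-deoxy-L-ribose (2-deoxy-L-erythro-pentose, open-chain form) | O=CC[C@@H](O)[C@@H](O)CO | starting material
22 | 2-deoxy-3,4-O-isopropylidene-L-erythro-pentopyranose (anomeric mixture) | OC1C[C@H]2OC(C)(C)O[C@H]2CO1 | intermediate
23 | 2-deoxy-3,4-O-isopropylidene-L-erythro-pentono-1,5-lactone | O=C1C[C@H]2OC(C)(C)O[C@H]2CO1 | intermediate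
24 | methyl 2-[(4R,5S)-5-(hydroxymethyl)-2,2-dimethyl-1,3-dioxolan-4-yl]acetate | COC(=O)C[C@H]1OC(C)(C)O[C@H]1CO | intermediate
25 | methyl 2-[(4R,5R)-5-formyl-2,2-dimethyl-1,3-dioxolan-4-yl]acetate | COC(=O)C[C@H]1OC(C)(C)O[C@H]1C=O | intermediate
26 | coupled allylic alcohol (C1 epimers): C1 carbinol bonded to C10 of the ring B cyclopentene, C2/C3 acetonide, C19 methyl ester | C=C1C[C@]23C[C@@]1(O[Si](C)(C)C(C)(C)C)CC[C@H]2C(=C[C@@H]3CO[Si](c4ccccc4)(c4ccccc4)C(C)(C)C)C(O)[C@@H]1OC(C)(C)O[C@@H]1CC(=O)OC | intermediate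
27 | enone: C1 ketone conjugated with C10=C5 | C=C1C[C@]23C[C@@]1(O[Si](C)(C)C(C)(C)C)CC[C@H]2C(=C[C@@H]3CO[Si](c4ccccc4)(c4ccccc4)C(C)(C)C)C(=O)[C@@H]1OC(C)(C)O[C@@H]1CC(=O)OC | intermediate
28 | threo hydroxy ester: (1R) allylic alcohol, C1–O threo to C2–O (not isolated) | C=C1C[C@]23C[C@@]1(O[Si](C)(C)C(C)(C)C)CC[C@H]2C(=C[C@@H]3CO[Si](c4ccccc4)(c4ccccc4)C(C)(C)C)[C@@H](O)[C@@H]1OC(C)(C)O[C@@H]1CC(=O)OC | intermediate
29 | δ-lactone without the C4 methyl group: C19 carbonyl, ring oxygen on C1, cis-fused C2/C3 acetonide, C10 substituent cis to the acetonide | C=C1C[C@]23C[C@@]1(O[Si](C)(C)C(C)(C)C)CC[C@H]2C(=C[C@@H]3CO[Si](c4ccccc4)(c4ccccc4)C(C)(C)C)[C@H]1OC(=O)C[C@H]2OC(C)(C)O[C@@H]12 | intermediate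
30 | iodomethane | CI | starting material
31 | Ireland–Claisen precursor: 4-methyl δ-lactone, methyl trans to the acetonide, B/C/D cyclopentenyl group at C1 | C=C1C[C@]23C[C@@]1(O[Si](C)(C)C(C)(C)C)CC[C@H]2C(=C[C@@H]3CO[Si](c4ccccc4)(c4ccccc4)C(C)(C)C)[C@H]1OC(=O)[C@H](C)[C@H]2OC(C)(C)O[C@@H]12 | intermediate
32 | cyclic trimethylsilyl ketene acetal of 31 (C4=C19) (not isolated) | C=C1C[C@]23C[C@@]1(O[Si](C)(C)C(C)(C)C)CC[C@H]2C(=C[C@@H]3CO[Si](c4ccccc4)(c4ccccc4)C(C)(C)C)[C@H]1OC(O[Si](C)(C)C)=C(C)[C@H]2OC(C)(C)O[C@@H]12 | intermediate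
33 | trimethylsilyl ester of 34 (not isolated) | C=C1C[C@]23C[C@@]1(O[Si](C)(C)C(C)(C)C)CC[C@H]2C2=C[C@@H]4OC(C)(C)O[C@@H]4[C@@](C)(C(=O)O[Si](C)(C)C)[C@H]2[C@@H]3CO[Si](c5ccccc5)(c5ccccc5)C(C)(C)C | intermediate
34 | ring A 1(10)-ene 19-acid: C4 quaternary (C18 β, C19 α), 5β-hydrogen, C2/C3 acetonide | C=C1C[C@]23C[C@@]1(O[Si](C)(C)C(C)(C)C)CC[C@H]2C2=C[C@@H]4OC(C)(C)O[C@@H]4[C@@](C)(C(=O)O)[C@H]2[C@@H]3CO[Si](c5ccccc5)(c5ccccc5)C(C)(C)C | intermediate
35 | 1β-iodo 19,10-lactone | C=C1C[C@]23C[C@@]1(O[Si](C)(C)C(C)(C)C)CC[C@H]2[C@@]12[C@H](I)[C@@H]4OC(C)(C)O[C@@H]4[C@@](C)(C(=O)O1)[C@H]2[C@@H]3CO[Si](c5ccccc5)(c5ccccc5)C(C)(C)C | intermediate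
36 | 19,10-lactone, C1 as CH2, both silyl ethers and the acetonide in place | C=C1C[C@]23C[C@@]1(O[Si](C)(C)C(C)(C)C)CC[C@H]2[C@@]12C[C@@H]4OC(C)(C)O[C@@H]4[C@@](C)(C(=O)O1)[C@H]2[C@@H]3CO[Si](c5ccccc5)(c5ccccc5)C(C)(C)C | intermediate
37 | 7,13-diol 2,3-acetonide of the 19,10-lactone | C=C1C[C@]23C[C@@]1(O)CC[C@H]2[C@@]12C[C@@H]4OC(C)(C)O[C@@H]4[C@@](C)(C(=O)O1)[C@H]2[C@@H]3CO | intermediate
38 | C7 aldehyde of 37 (not isolated) | C=C1C[C@]23C[C@@]1(O)CC[C@H]2[C@@]12C[C@@H]4OC(C)(C)O[C@@H]4[C@@](C)(C(=O)O1)[C@H]2[C@@H]3C=O | intermediate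
39 | 2,3-acetonide of the target gibberellin (C7 acid, 13-hydroxy, 19,10-lactone) | C=C1C[C@]23C[C@@]1(O)CC[C@H]2[C@@]12C[C@@H]4OC(C)(C)O[C@@H]4[C@@](C)(C(=O)O1)[C@H]2[C@@H]3C(=O)O | intermediate
40 | target gibberellin: ent-2α,3α,10,13-tetrahydroxy-20-norgibberell-16-ene-7,19-dioic acid 19,10-lactone (2β,3β,13-triol in the usual gibberellin drawing) | C=C1C[C@]23C[C@@]1(O)CC[C@H]2[C@@]12C[C@H](O)[C@H](O)[C@@](C)(C(=O)O1)[C@H]2[C@@H]3C(=O)O | target

**Step count and risk**

Total step count: 26. Longest linear sequence: 21 steps (steps 1–5, 7–12 and 17–26).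

Steps most likely to fail:

1. Step 21 (key step). Enolisation of the hindered tertiary C4–H may be slow, or the lithium enolate may expel the C3 oxygen before it is silylated. Fallback: the ketene acetal is made by hydrosilylation of an α-methylene lactone, so that no metal enolate of the methylated lactone is formed. It sets out from 29: LiN(iPr)2 and then Me2N=CH2 iodide at −78 °C should give the Mannich base F1, and MeI followed by NaHCO3 should give the α-methylene lactone F2. RhCl(PPh3)3 (cat.) and Et3SiH in toluene then deliver hydrogen to the exocyclic methylene carbon and silicon to the carbonyl oxygen (1,4-hydrosilylation), which gives the triethylsilyl ketene acetal F3. Heating at 80 °C should rearrange it to the triethylsilyl ester F4, and aqueous citric acid then gives acid 34, where the route is rejoined.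

2. Step 7. The β,β-disubstituted enone may be too hindered for the cycloaddition, or the Lewis acid may destroy the diene or cleave a silyl ether first. Fallback: stepwise annulation by two Michael additions, with the two ketones told apart afterwards. It sets out from 11 and 13: TiCl4-mediated Mukaiyama–Michael addition of 13 to 11 at −78 °C should give the vinyl ketone F5, again anti to the C6 side chain. KOt-Bu (cat.) in t-BuOH/THF then closes ring C by intramolecular Michael addition of the C9 enolate and gives the cis-fused diketone F6. Ethylene glycol with PPTS should ketalise the cyclohexanone carbonyl C13 in preference to the hindered cyclopentanone carbonyl C10 and give the mono-ketal F7. NaBH4 reduces C10 to the ketal alcohol F8, and 1 M HCl in THF frees the C13 ketone to give 16, where the route is rejoined.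

3. Step 19. Facial selectivity of the hydride addition may be poor (lithium chelation would favour the C1 epimer), or conjugate reduction of the enone may compete. Fallback: deliberate formation of the other epimer and inversion on ring closure. It sets out from 27: Zn(BH4)2 in Et2O at −20 °C (chelation control, 1,2-selective) should give the erythro hydroxy ester F9, LiOH in THF/H2O the erythro hydroxy acid F10, and PPh3/DIAD (Mitsunobu lactonisation with inversion at C1) the lactone 29, where the route is rejoined.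

Further compounds
F1 | step 21 | Mannich base: 4-(dimethylaminomethyl) derivative of lactone 29 (C4 epimers) | C=C1C[C@]23C[C@@]1(O[Si](C)(C)C(C)(C)C)CC[C@H]2C(=C[C@@H]3CO[Si](c4ccccc4)(c4ccccc4)C(C)(C)C)[C@H]1OC(=O)C(CN(C)C)[C@H]2OC(C)(C)O[C@@H]12
F2 | step 21 | α-methylene lactone: 4-methylidene derivative of lactone 29 | C=C1C[C@]23C[C@@]1(O[Si](C)(C)C(C)(C)C)CC[C@H]2C(=C[C@@H]3CO[Si](c4ccccc4)(c4ccccc4)C(C)(C)C)[C@H]1OC(=O)C(=C)[C@H]2OC(C)(C)O[C@@H]12
F3 | step 21 | cyclic triethylsilyl ketene acetal (C4=C19) of lactone 31 | C=C1C[C@]23C[C@@]1(O[Si](C)(C)C(C)(C)C)CC[C@H]2C(=C[C@@H]3CO[Si](c4ccccc4)(c4ccccc4)C(C)(C)C)[C@H]1OC(O[Si](CC)(CC)CC)=C(C)[C@H]2OC(C)(C)O[C@@H]12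
F4 | step 21 | triethylsilyl ester of acid 34 | C=C1C[C@]23C[C@@]1(O[Si](C)(C)C(C)(C)C)CC[C@H]2C2=C[C@@H]4OC(C)(C)O[C@@H]4[C@@](C)(C(=O)O[Si](CC)(CC)CC)[C@H]2[C@@H]3CO[Si](c5ccccc5)(c5ccccc5)C(C)(C)C
F5 | step 7 | vinyl ketone: (3R,4S)-4-[(tert-butyldiphenylsilyloxy)methyl]-3-(2-oxobut-3-en-1-yl)-3-(prop-2-yn-1-yl)cyclopentan-1-one | C#CC[C@]1(CC(=O)C=C)CC(=O)C[C@@H]1CO[Si](c2ccccc2)(c2ccccc2)C(C)(C)C
F6 | step 7 | cis-fused diketone: C10 and C13 ketones, C8 propargyl, C7 silyl ether | C#CC[C@]12CC(=O)CC[C@H]1C(=O)C[C@@H]2CO[Si](c3ccccc3)(c3ccccc3)C(C)(C)C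
F7 | step 7 | mono-ketal: C13 ethylene ketal of the diketone, C10 ketone free | C#CC[C@]12CC3(OCCO3)CC[C@H]1C(=O)C[C@@H]2CO[Si](c4ccccc4)(c4ccccc4)C(C)(C)C
F8 | step 7 | ketal alcohol: C13 ethylene ketal, C10 secondary alcohol | C#CC[C@]12CC3(OCCO3)CC[C@H]1[C@@H](O)C[C@@H]2CO[Si](c4ccccc4)(c4ccccc4)C(C)(C)C
F9 | step 19 | erythro hydroxy ester: C1 epimer of 28 | C=C1C[C@]23C[C@@]1(O[Si](C)(C)C(C)(C)C)CC[C@H]2C(=C[C@@H]3CO[Si](c4ccccc4)(c4ccccc4)C(C)(C)C)[C@H](O)[C@@H]1OC(C)(C)O[C@@H]1CC(=O)OC
F10 | step 19 | erythro hydroxy acid from the erythro hydroxy ester | C=C1C[C@]23C[C@@]1(O[Si](C)(C)C(C)(C)C)CC[C@H]2C(=C[C@@H]3CO[Si](c4ccccc4)(c4ccccc4)C(C)(C)C)[C@H](O)[C@@H]1OC(C)(C)O[C@@H]1CC(=O)O
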